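- If partner enters the solution at a steady rate, so that [partner] climbs in proportion to time while [substrate] stays near its charge, then target forms by a pseudo-first-order step in partner, its rate grows with time, and integrating that rate makes target rise with the square of the time.

- Wednesday's: substrate 0.40 M; solid reagent 0.50 equiv; the very flask that is asked about, followed so far
- flask: substrate 0.40 M; solid reagent 0.500 equiv; time 2.0 d

Wednesday's run (percent of the substrate charged): time / h: target / % = 4.00: 0.2; 8.00: 0; 12.0: 0.7; 15.0: 1.0; 20.0: 2.1; 25.0: 3.1

(readings scatter by 0.3 percentage points)

- in percentages every species weighs as the substrate in it: one side product B counts as two
- as a solid, counted per litre of solution: solid reagent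
- candidate steps: substrate + partner -> target; substrate -> side product A; 2 substrate -> side product B; solid reagent <-> partner
- at the start none of the solid reagent is in solution

1. the target standing at 2.0 d, as a percentage of the substrate charged
2. the change that raises the amount of target at 2.0 d, in percent of the substrate charged most ("none" if none brings more than 2 percentage points) (delta / eta / none)
3. amount of target at 2.0 d, in percent of the substrate charged, after delta

- delta: doubling the dissolution coefficient of the solid reagent, all else as stated
- eta: doubling the solubility of the solid reagent, all else as stated

- Wednesday's flask read 3.1 % at 25.0 h, so a square law through that reading gave 142 h; I named this the full-charge time, the time at which target on that law equals the substrate charged, so that target as a fraction of the charge is the square of the time divided by it.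
- I doubted that a single reading could carry a law, but the full-charge time gave 1.98 % at 20.0 h against the 2.1 % read there, a gap smaller than the scatter of 0.3 percentage points.
- Carried to 2.0 d, the full-charge time gave 11.4 %, but that assumed steady entry of partner and standing substrate for almost twice as long, and the readings are of target, not of [partner] or [substrate], while both side steps may consume substrate.
- So I also continued straight from the last reading along the slope of the last two, as if the rate stopped rising, which gave 7.70 %; I committed to this, with 11.4 % as my top.
- If partner enters at the dissolution coefficient times the distance of [partner] from the solubility, doubling either setting doubles its early entry, which put delta near 15.4 % by my reckoning, but eta also raises the ceiling on [partner], so I chose eta.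
- The forecast gave 10.5 %, above my figure, with eta as best and 18 % after delta, saying “There is no sign of saturation yet”.
- The flask gave 6.31 %, with 10.3 % after delta and eta as best, its gain 5.7 points against 4 points for delta.

    substrate + partner → target (k = 0.00170 /M/min)
    substrate → side product A (k = 3.00 × 10⁻⁴ /min)
    2 substrate → side product B (k = 4.30 × 10⁻⁴ /M/min)
    solid reagent ⇌ partner, rate k4*(cs4 - [partner]) while solid is left; crystals form when [partner] > cs4 (solubility = 0.130 M, k = 2.90 × 10⁻⁴ /min)

- At 2.0 d the flask held 0.552 of what the full-charge time gave, with substrate at 22.0 % by then. On the neighbouring flask left until 8.0 d, the same full-charge time gave 183 %, more than the whole charge, whereas that flask stood at 12.3 % of target with 0.35 % of its substrate left.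

The data are simulated from invented constants; scatter was added.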